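The gamma run, richer in partner than delta or epsilon, stands at 12.0 h with 39% target against 62% side product.

| flask | substrate | partner | remark | time |
|---|---|---|---|---|
| delta | 0.10 M | 0.11 M | run made earlier |  |
| epsilon | 0.10 M | 0.15 M | run made earlier |  |
| gamma | 0.10 M | 0.24 M | run made earlier |  |
| oak | 0.10 M | 0.110 M (fed, over 12 h) | all else is in the flask from the start; the feed brings no volume worth counting | 20 h |
| alder | 0.10 M (fed, over 12 h) | 0.110 M | all else is in the flask from the start; the feed brings no volume worth counting | 20 h |
| cedar | 0.10 M | 0.110 M | everything together at the start | 20 h |
| ash | 0.10 M (in portions, 3, over 12 h) | 0.110 M | first portion at the start, last at 12 h | 20 h |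

| run | time / h | target / % | side product / % |
|---|---|---|---|
| delta | 1.00 | 16 | 54 |
| delta | 2.00 | 21 | 67 |
| delta | 5.00 | 21 | 79 |
| delta | 12.0 | 24 | 77 |
| epsilon | 3.00 | 25 | 68 |
| epsilon | 6.00 | 28 | 75 |
| epsilon | 10.0 | 28 | 72 |
| epsilon | 12.0 | 26 | 71 |
| gamma | 3.00 | 39 | 58 |
| gamma | 6.00 | 39 | 59 |
| gamma | 10.0 | 39 | 62 |
| gamma | 12.0 | 39 | 62 |

(readings scatter by 1.5 percentage points)

- the earlier runs were read with a standard deviation of 1.5 percentage points

- the best flask by share of target in target plus side product; "all alike" if 1.5 percentage points covers them all (oak / alder / cedar / ash / all alike)
- share of target in target plus side product at the end, oak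
- share of target in target plus side product at the end, alder
- share of target in target plus side product at the end, cedar
- share of target in target plus side product at the end, ash

What does gamma give? Its ratio over charged partner is 2.62 M⁻¹. But target consumes partner, so I put that back and count no other loss of partner: my reckoned mean [partner] is 0.220 M, and the ratio over it is 2.85 M⁻¹. This is an apparent selectivity factor, target formed per side product per molar of that reckoned mean [partner].

And cedar? At charged [partner] my first share is 23.9%. That target lowers my reckoned mean [partner] to 0.0981 M, so on the second round my share is 21.9%.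

Oak has no partner at the start, so what does its substrate see? Delta's first reading gives a substrate decay of 1.20 h⁻¹, of which the side path takes 0.929 h⁻¹, a mean life of 1.08 h. Oak's feed runs at 0.009167 M h⁻¹, so the first ratio is apparent selectivity factor times feed times life, 0.0282. The target path shortens that life by the factor one plus this ratio, and the second round gives my share for oak, 2.67%.

The weak spot: alder and ash? If partner keeps for 12 h, they follow cedar's path. Partner is never read in these runs, and I have not worked out from them how well it keeps. I therefore give those two no firm number.

The forecast names cedar, with oak 2.7%, alder 22.6%, cedar 22.6% and ash 22.6%, holding that “Dosing substrate gains nothing”.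

The flasks give oak 2.29%, alder 4.82%, cedar 21.5% and ash 8.37%, so cedar is best.

    substrate + partner → target (k = 3.70 M⁻¹ h⁻¹)
    partner → decomposed reagent (k = 0.430 h⁻¹)
    substrate → side product (k = 0.950 h⁻¹)

In alder at 10.0 h, partner is down to 1.03% of its charge, decomposed reagent stands at 0.104 M, and target at 4.76%. Oak's reckoned 2.67% lies above its 2.29%. The neighbour of oak, fed 0.44 M of partner over the same 12 h, has a feed of 0.03667 M h⁻¹. With the apparent selectivity factor 2.85 M⁻¹ and life 1.08 h, its first ratio is 0.113 and its second-round share 9.19%. That neighbour gives 8.08%, with 91.9% side product.

The readings stem from a simulated flask from invented constants; scatter was added.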